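**Retrosynthetic overview**
1. 20 ⇒ 18: remove the CHO. C5'–H of ring A is the only aromatic C–H in the depside, so formylation is left to the end.
2. 18 ⇒ acid 15 (ring A, bis-benzyl ether) + phenol 13 (ring B): cut the depside C(O)–O bond.
3. 13 and 15 ⇒ one common arene, methyl 2,4-dihydroxy-3,6-dimethylbenzoate 6. For 13: C5 formylation, deoxygenation to CH3, 4-OBn, 2-OMe, debenzylation. For 15: bis-benzylation, saponification.
4. 6 ⇒ cyclohexane-1,3-dione 4 (aromatisation) ⇒ dimethyl malonate 1 + (E)-hex-4-en-3-one 2. An intermolecular Michael addition makes the C1–C6 bond, and a ring-closing Claisen (Dieckmann) condensation in the same pot makes C2–C3.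
5. Ring order: step 1 is the only ring-forming event and step 2 aromatises the ring. The material is then split, ring B is elaborated first and ring A second, and the two are joined in step 10.

Assumption: the SMILES has no stereodescriptor and the molecule has no stereocentre or stable stereogenic axis, so the target is achiral and no asymmetric step is needed. The sp3 centres in 3, 4, 5, 7 and 19 are transient and form as mixtures.

**Step 1**
Reactants: 1 dimethyl malonate; 2 (E)-hex-4-en-3-one
Product: 4 methyl 3,6-dimethyl-2,4-dioxocyclohexane-1-carboxylate, via malonate Michael adduct 3 (not isolated)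
Conditions: NaOMe (1.1 equiv), MeOH, 0 °C → reflux, 4 h; then 2 M HCl, 0 °C
Reagents that add atoms: none
Why: Michael addition of the soft malonate enolate to the enone β-carbon forges the C1–C6 bond between the two fragments, then the ethyl-ketone enolate of 3 closes the six-membered ring on one malonate ester (Dieckmann-type Claisen condensation), driven by deprotonation of the acidic tricarbonyl product; the three sp3 centres form as a mixture and are erased in step 2.

**Step 2**
Reactants: 4 methyl 3,6-dimethyl-2,4-dioxocyclohexane-1-carboxylate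
Product: 6 methyl 2,4-dihydroxy-3,6-dimethylbenzoate, via 3-bromo dione 5 (not isolated)
Conditions: NBS (1.0 equiv), DMF, 0 °C, 1 h; then 80 °C, 3 h
Reagents that add atoms: none
Why: Halogenation–elimination aromatisation (α-bromination of the enolised 1,3-dione, thermal dehydrobromination, tautomerisation) gives the resorcinol, and the dione enol consumes the single equivalent of NBS at 0 °C before any arene exists, so C5 stays unbrominated.

**Step 3**
Reactants: 6 methyl 2,4-dihydroxy-3,6-dimethylbenzoate
Product: 8 methyl 5-formyl-2,4-dihydroxy-3,6-dimethylbenzoate, via α-chlorobenzyl methyl ether 7 (not isolated)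
Conditions: Cl2CHOMe (1.5 equiv), TiCl4 (3 equiv), CH2Cl2, −10 → 0 °C, 2 h; then ice/1 M HCl
Reagents that add atoms: dichloromethyl methyl ether, COC(Cl)Cl; water, O
Why: Rieche formylation is regiochemically unambiguous because C5 is the only free ring position, ortho to 4-OH and para to 2-OH, and aqueous acid hydrolyses the α-chloro ether 7 to the aldehyde.

**Step 4**
Reactants: 8 methyl 5-formyl-2,4-dihydroxy-3,6-dimethylbenzoate
Product: 10 methyl 2,4-dihydroxy-3,5,6-trimethylbenzoate, via hydroxymethyl arene 9 (not isolated)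
Conditions: Et3SiH (3 equiv), TFA–CH2Cl2 (1:1), 0 °C → rt, 6 h
Reagents that add atoms: none
Why: In this ionic hydrogenation the protonated aldehyde and then the o,p-dihydroxy-stabilised benzylic cation from 9 each take hydride from the silane, no diarylmethane can form because no ring C–H is left, and the ester and phenols are inert to TFA.

**Step 5**
Reactants: 10 methyl 2,4-dihydroxy-3,5,6-trimethylbenzoate
Product: 11 methyl 4-(benzyloxy)-2-hydroxy-3,5,6-trimethylbenzoate
Conditions: BnBr (1.05 equiv), K2CO3 (1.2 equiv), acetone, reflux, 12 h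
Reagents that add atoms: benzyl bromide, BrCc1ccccc1
Why: Williamson etherification selects the 4-OH because the 2-OH is held in a strong intramolecular hydrogen bond to the ester carbonyl and is much less acidic and nucleophilic under weak base with one equivalent of halide.

**Step 6**
Reactants: 11 methyl 4-(benzyloxy)-2-hydroxy-3,5,6-trimethylbenzoate
Product: 12 methyl 4-(benzyloxy)-2-methoxy-3,5,6-trimethylbenzoate
Conditions: MeI (3 equiv), K2CO3 (3 equiv), DMF, 50 °C, 12 h
Reagents that add atoms: iodomethane, CI
Why: Williamson methylation in a polar aprotic solvent with excess MeI alkylates the chelated 2-OH, which is the only nucleophilic site left.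

**Step 7**
Reactants: 12 methyl 4-(benzyloxy)-2-methoxy-3,5,6-trimethylbenzoate
Product: 13 methyl 4-hydroxy-2-methoxy-3,5,6-trimethylbenzoate
Conditions: H2 (1 atm), 10% Pd/C, EtOAc, rt
Reagents that add atoms: none
Why: Catalytic hydrogenolysis cleaves only the benzylic C–O bond, while the aryl methyl ether, methyl ester and ring methyls are inert.

**Step 8**
Reactants: 6 methyl 2,4-dihydroxy-3,6-dimethylbenzoate
Product: 14 methyl 2,4-bis(benzyloxy)-3,6-dimethylbenzoate
Conditions: BnBr (2.6 equiv), K2CO3 (4 equiv), DMF, 70 °C, 12 h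
Reagents that add atoms: benzyl bromide, BrCc1ccccc1
Why: Exhaustive Williamson benzylation masks both phenols, so neither competes as a nucleophile in step 10 and the ester can be saponified without a deactivating phenolate or a decarboxylation-prone free resorcylic acid.

**Step 9**
Reactants: 14 methyl 2,4-bis(benzyloxy)-3,6-dimethylbenzoate
Product: 15 2,4-bis(benzyloxy)-3,6-dimethylbenzoic acid
Conditions: KOH (10 equiv), DMSO–H2O (4:1), 95 °C, 12 h; then 2 M HCl, 0 °C
Reagents that add atoms: potassium hydroxide, [K+].[OH-]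
Why: Saponification (BAc2) of the di-ortho-substituted ester succeeds with poorly solvated hydroxide in hot aqueous DMSO, the benzyl ethers are base-stable, and the O-protected acid does not decarboxylate on cold acidification.

**Step 10**
Reactants: 15 2,4-bis(benzyloxy)-3,6-dimethylbenzoic acid; 13 methyl 4-hydroxy-2-methoxy-3,5,6-trimethylbenzoate
Product: 17 methyl 4-{[2,4-bis(benzyloxy)-3,6-dimethylbenzoyl]oxy}-2-methoxy-3,5,6-trimethylbenzoate, via mixed trifluoroacetic anhydride 16 (not isolated)
Conditions: TFAA (4 equiv), toluene, rt, 6–16 h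
Reagents that add atoms: none
Why: In this mixed-anhydride esterification TFAA turns the electron-rich hindered acid into the acylium-like anhydride 16, which is captured by the only OH of 13 despite the di-ortho substitution on both partners, and the benzyl ethers, methyl ester and OMe tolerate TFA in toluene at rt.

**Step 11**
Reactants: 17 methyl 4-{[2,4-bis(benzyloxy)-3,6-dimethylbenzoyl]oxy}-2-methoxy-3,5,6-trimethylbenzoate
Product: 18 methyl 4-[(2,4-dihydroxy-3,6-dimethylbenzoyl)oxy]-2-methoxy-3,5,6-trimethylbenzoate
Conditions: H2 (1 atm), 10% Pd/C, EtOAc, rt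
Reagents that add atoms: none
Why: Neutral catalytic hydrogenolysis removes both benzyl ethers without touching the aryl ester, methyl ester or methyl ether, and no reducible aldehyde is present yet.

**Step 12**
Reactants: 18 methyl 4-[(2,4-dihydroxy-3,6-dimethylbenzoyl)oxy]-2-methoxy-3,5,6-trimethylbenzoate
Product: 20 methyl 4-[(5-formyl-2,4-dihydroxy-3,6-dimethylbenzoyl)oxy]-2-methoxy-3,5,6-trimethylbenzoate, via depside α-chlorobenzyl methyl ether 19 (not isolated)
Conditions: Cl2CHOMe (2 equiv), TiCl4 (5 equiv), CH2Cl2, −20 → 0 °C, 1–2 h; then ice/1 M HCl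
Reagents that add atoms: dichloromethyl methyl ether, COC(Cl)Cl; water, O
Why: This Rieche formylation repeats step 3 on the same resorcylate ring, where C5'–H is the only aromatic C–H of 18 (ortho to 4'-OH, para to 2'-OH), so only 20 can form, and keeping the temperature at or below 0 °C spares the depside ester and the B-ring o-methoxy ester.

**Compound list**
1 | dimethyl malonate | COC(=O)CC(=O)OC | starting material
2 | (E)-hex-4-en-3-one | C/C=C/C(=O)CC | starting material
3 | dimethyl 2-(4-oxohexan-2-yl)propanedioate (racemic, not isolated) | COC(=O)C(C(=O)OC)C(C)CC(=O)CC | intermediate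
4 | methyl 3,6-dimethyl-2,4-dioxocyclohexane-1-carboxylate (racemic diastereomer/enol mixture) | COC(=O)C1C(C)CC(=O)C(C)C1=O | intermediate
5 | methyl 3-bromo-3,6-dimethyl-2,4-dioxocyclohexane-1-carboxylate (mixture, not isolated) | COC(=O)C1C(C)CC(=O)C(C)(Br)C1=O | intermediate
6 | methyl 2,4-dihydroxy-3,6-dimethylbenzoate | COC(=O)c1c(C)cc(O)c(C)c1O | intermediate
7 | methyl 5-[chloro(methoxy)methyl]-2,4-dihydroxy-3,6-dimethylbenzoate (drawn metal-free, not isolated) | COC(=O)c1c(C)c(C(Cl)OC)c(O)c(C)c1O | intermediate
8 | methyl 5-formyl-2,4-dihydroxy-3,6-dimethylbenzoate | COC(=O)c1c(C)c(C=O)c(O)c(C)c1O | intermediate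
9 | methyl 2,4-dihydroxy-5-(hydroxymethyl)-3,6-dimethylbenzoate (not isolated) | COC(=O)c1c(C)c(CO)c(O)c(C)c1O | intermediate
10 | methyl 2,4-dihydroxy-3,5,6-trimethylbenzoate | COC(=O)c1c(C)c(C)c(O)c(C)c1O | intermediate
11 | methyl 4-(benzyloxy)-2-hydroxy-3,5,6-trimethylbenzoate | COC(=O)c1c(C)c(C)c(OCc2ccccc2)c(C)c1O | intermediate
12 | methyl 4-(benzyloxy)-2-methoxy-3,5,6-trimethylbenzoate | COC(=O)c1c(C)c(C)c(OCc2ccccc2)c(C)c1OC | intermediate
13 | methyl 4-hydroxy-2-methoxy-3,5,6-trimethylbenzoate | COC(=O)c1c(C)c(C)c(O)c(C)c1OC | intermediate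
14 | methyl 2,4-bis(benzyloxy)-3,6-dimethylbenzoate | COC(=O)c1c(C)cc(OCc2ccccc2)c(C)c1OCc3ccccc3 | intermediate
15 | 2,4-bis(benzyloxy)-3,6-dimethylbenzoic acid | OC(=O)c1c(C)cc(OCc2ccccc2)c(C)c1OCc3ccccc3 | intermediate
16 | 2,4-bis(benzyloxy)-3,6-dimethylbenzoic trifluoroacetic anhydride (not isolated) | O=C(OC(=O)C(F)(F)F)c1c(C)cc(OCc2ccccc2)c(C)c1OCc3ccccc3 | intermediate
17 | methyl 4-{[2,4-bis(benzyloxy)-3,6-dimethylbenzoyl]oxy}-2-methoxy-3,5,6-trimethylbenzoate | COC(=O)c1c(C)c(C)c(OC(=O)c2c(C)cc(OCc3ccccc3)c(C)c2OCc4ccccc4)c(C)c1OC | intermediate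
18 | methyl 4-[(2,4-dihydroxy-3,6-dimethylbenzoyl)oxy]-2-methoxy-3,5,6-trimethylbenzoate | COC(=O)c1c(C)c(C)c(OC(=O)c2c(C)cc(O)c(C)c2O)c(C)c1OC | intermediate
19 | methyl 4-({5-[chloro(methoxy)methyl]-2,4-dihydroxy-3,6-dimethylbenzoyl}oxy)-2-methoxy-3,5,6-trimethylbenzoate (drawn metal-free, not isolated) | COC(=O)c1c(C)c(C)c(OC(=O)c2c(C)c(C(Cl)OC)c(O)c(C)c2O)c(C)c1OC | intermediate
20 | methyl 4-[(5-formyl-2,4-dihydroxy-3,6-dimethylbenzoyl)oxy]-2-methoxy-3,5,6-trimethylbenzoate (CNP0316552.0, achiral) | COC(=O)c1c(C)c(C)c(OC(=O)c2c(C)c(C=O)c(O)c(C)c2O)c(C)c1OC | target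

**Totals**
Total step count: 12.
Longest linear sequence: 10 (steps 1–7, then 10–12). The ring-A branch (steps 8–9) leaves the main line at 6.

**Three steps most likely to fail**

Step 12 (Rieche formylation of the finished depside). The risks are TiCl4-induced cleavage of the aryl ester, chelation-assisted loss of the B-ring 2-OMe, and incomplete conversion.
The fallback installs the aldehyde before the ester bond is made. It sets out from aldehyde 8 and phenol 13 and returns to the route at 20. Compound 8 is dissolved in cold concentrated H2SO4 (0 °C → rt, acylium-type AAc1 cleavage of the hindered ester, then ice) to give 5-formyl-2,4-dihydroxy-3,6-dimethylbenzoic acid F1. F1 and 13 are then stirred with TFAA in toluene at rt. This passes through 5-formyl-2,4-dihydroxy-3,6-dimethylbenzoic trifluoroacetic anhydride F2 and gives 20 directly. Both phenols of F1 are locked in intramolecular hydrogen bonds (2-OH to the carboxyl, 4-OH to the formyl group) and flanked by methyl groups, so they compete poorly for acyl transfer. No strong Lewis acid ever meets the depside.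

Step 10 (esterification of a di-ortho-substituted acid with a di-ortho-substituted phenol). The risks are slow acyl transfer and loss of the 2-O-benzyl group from the acylium-like anhydride.
The fallback changes the protecting-group pattern so that the acid is less hindered and activated by hydrogen bonding. It sets out from 6 and returns to the route at 18.
- Selective Williamson benzylation (BnBr 1.05 equiv, K2CO3, acetone, reflux) gives methyl 4-(benzyloxy)-2-hydroxy-3,6-dimethylbenzoate F3.
- KOH in DMSO–H2O at 90 °C, then cold HCl, gives 4-(benzyloxy)-2-hydroxy-3,6-dimethylbenzoic acid F4.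
- DCC in toluene at rt with 13 proceeds through N,N'-dicyclohexyl-O-[4-(benzyloxy)-2-hydroxy-3,6-dimethylbenzoyl]isourea F5 to methyl 4-{[4-(benzyloxy)-2-hydroxy-3,6-dimethylbenzoyl]oxy}-2-methoxy-3,5,6-trimethylbenzoate F6.
- Hydrogenolysis (H2, Pd/C, EtOAc) then delivers 18.

Step 2 (one-equivalent bromination/dehydrobromination). The risks are partial bromination of the product at C5 with unreacted dione left over, and sluggish HBr loss.
The fallback over-oxidises on purpose and then reduces. It sets out from 4 and returns to the route at 6. Br2 (2.1 equiv) in AcOH at rt aromatises the ring and brominates the one free position, giving methyl 5-bromo-2,4-dihydroxy-3,6-dimethylbenzoate F7 as a single crystalline product. Catalytic hydrodebromination (H2 1 atm, Pd/C, NaOAc, MeOH) then gives 6.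

**Further compounds**
F1 | step 12 | 5-formyl-2,4-dihydroxy-3,6-dimethylbenzoic acid | OC(=O)c1c(C)c(C=O)c(O)c(C)c1O
F2 | step 12 | 5-formyl-2,4-dihydroxy-3,6-dimethylbenzoic trifluoroacetic anhydride | O=C(OC(=O)C(F)(F)F)c1c(C)c(C=O)c(O)c(C)c1O
F3 | step 10 | methyl 4-(benzyloxy)-2-hydroxy-3,6-dimethylbenzoate | COC(=O)c1c(C)cc(OCc2ccccc2)c(C)c1O
F4 | step 10 | 4-(benzyloxy)-2-hydroxy-3,6-dimethylbenzoic acid | OC(=O)c1c(C)cc(OCc2ccccc2)c(C)c1O
F5 | step 10 | N,N'-dicyclohexyl-O-[4-(benzyloxy)-2-hydroxy-3,6-dimethylbenzoyl]isourea | O=C(OC(=NC1CCCCC1)NC2CCCCC2)c3c(C)cc(OCc4ccccc4)c(C)c3O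
F6 | step 10 | methyl 4-{[4-(benzyloxy)-2-hydroxy-3,6-dimethylbenzoyl]oxy}-2-methoxy-3,5,6-trimethylbenzoate | COC(=O)c1c(C)c(C)c(OC(=O)c2c(C)cc(OCc3ccccc3)c(C)c2O)c(C)c1OC
F7 | step 2 | methyl 5-bromo-2,4-dihydroxy-3,6-dimethylbenzoate | COC(=O)c1c(C)c(Br)c(O)c(C)c1O
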